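**Plan**

1. Rings: A and E are the two 3,5-dihydroxyphenoxy rings, B the benzene ring fused only to the dioxin, C the central benzene ring (dioxin- and furan-fused), D the outer benzene ring of the dibenzofuran.
2. Cuts, in retrosynthetic order: (i) the dioxin C–O bond from the ring-C oxygen next to the C–D biaryl bond to ring B (oxidative phenol C–O coupling, modelled on the presumed biosynthesis of eckols); (ii) the other dioxin C–O bond (Ullmann), giving an A–O–B aryl iodide and a C/D/E dibenzofuranol; (iii) the biaryl C–C bond (Pd C–H arylation) and (iv) the furan C–O bond (Ullmann) of the dibenzofuran, giving an E–O–D aryl iodide and a ring-C bromophenol.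
3. Forward: one diiodide (Chan–Lam coupling) is desymmetrized and serves as both the A–O–B and the E–O–D unit; ring C comes from 5-hydroxyvanillin; first diaryl ether, then the furan ring, then the second diaryl ether, then the dioxin ring last, then global demethylation.
4. Enabling feature: in ring B the carbon that must take the second dioxin oxygen is a C–H para to the ring-B hydroxyl that sits ortho to the ring-A ether, and the ring-C bay hydroxyl is held beside it through the first dioxin oxygen, so oxidation of that one phenol makes exactly this carbon electrophilic inside a six-membered array.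
5. Stereochemistry: none to set.

Key step: step 15

Remark on the chemistry: the target SMILES has no stereocentre and no configurationally stable axis, so the compound is achiral and "single enantiomer" is taken to mean the compound itself.

**Route**

Step 1
Reactants: 1 4-methoxyphenol
Product: 2 2,6-diiodo-4-methoxyphenol
Conditions: I2 (2.1 equiv), KI, aq. NaOH (2.2 equiv), 0 °C to rt
Reagents that add atoms: iodine, II
Why: Electrophilic aromatic iodination of the phenolate should go to both positions ortho to the hydroxyl because the para position is blocked by the methoxy group.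

Step 2
Reactants: 2 2,6-diiodo-4-methoxyphenol; 3 (3,5-dimethoxyphenyl)boronic acid
Product: 4 2-(3,5-dimethoxyphenoxy)-1,3-diiodo-5-methoxybenzene
Conditions: Cu(OAc)2 (0.2 equiv), pyridine (3 equiv), 4 Å MS, CH2Cl2, O2 (1 atm), rt
Reagents that add atoms: none
Why: Chan–Lam oxidative O-arylation runs at room temperature, where the two C–I bonds are inert to copper, and is precedented for 2,6-diiodophenols.

Step 3
Reactants: 4 2-(3,5-dimethoxyphenoxy)-1,3-diiodo-5-methoxybenzene
Product: 7 2-(3,5-dimethoxyphenoxy)-3-iodo-5-methoxyphenol, via arylmagnesium chloride 5 (not isolated), via aryl dimethyl boronate 6 (not isolated)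
Conditions: i-PrMgCl·LiCl (1.05 equiv), THF, −40 °C; B(OMe)3, −40 to 0 °C; then AcOH, 30% H2O2, 0 °C to rt
Reagents that add atoms: isopropylmagnesium chloride–lithium chloride, CC(C)[Mg]Cl.[Li+].[Cl-] (Mg and Cl of 5); trimethyl borate, COB(OC)OC (boron group of 6); hydrogen peroxide, OO (oxygen of the new OH in 7)
Why: Iodine–magnesium exchange should stop after one iodide because the arylmagnesium formed is electron-rich, and borylation followed by oxidative hydroxy-deboronation turns that one C–I bond into C–OH.

Step 4
Reactants: 7 2-(3,5-dimethoxyphenoxy)-3-iodo-5-methoxyphenol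
Product: 8 2-(3,5-dimethoxyphenoxy)-1-iodo-3,5-dimethoxybenzene
Conditions: MeI, K2CO3, acetone, reflux
Reagents that add atoms: iodomethane, CI
Why: Williamson etherification of the only free phenol gives the E–O–D aryl iodide.

Step 5
Reactants: 7 2-(3,5-dimethoxyphenoxy)-3-iodo-5-methoxyphenol
Product: 9 2-(3,5-dimethoxyphenoxy)-1-iodo-5-methoxy-3-(propan-2-yloxy)benzene
Conditions: 2-bromopropane, K2CO3, DMF, 60 °C
Reagents that add atoms: 2-bromopropane, CC(C)Br
Why: Williamson etherification installs an isopropyl ether that can later be removed without touching methyl ethers, giving the A–O–B aryl iodide.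

Step 6
Reactants: 10 3,4-dihydroxy-5-methoxybenzaldehyde
Product: 11 4-(benzyloxy)-3-hydroxy-5-methoxybenzaldehyde
Conditions: BnBr (1.0 equiv), NaHCO3, NaI (cat.), DMF, 40 °C
Reagents that add atoms: benzyl bromide, BrCc1ccccc1
Why: Regioselective Williamson etherification: the hydroxyl para to the formyl group is the more acidic one and is the only one ionized by the weak base.

Step 7
Reactants: 11 4-(benzyloxy)-3-hydroxy-5-methoxybenzaldehyde
Product: 12 4-(benzyloxy)-2-bromo-3-hydroxy-5-methoxybenzaldehyde
Conditions: Br2 (1.05 equiv), NaOAc, AcOH, rt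
Reagents that add atoms: bromine, BrBr
Why: Electrophilic aromatic bromination should go to the position ortho to the free hydroxyl and para to the methoxy group (between OH and CHO), as in the bromination of isovanillin.

Step 8
Reactants: 12 4-(benzyloxy)-2-bromo-3-hydroxy-5-methoxybenzaldehyde
Product: 13 4-(benzyloxy)-2-bromo-5-methoxy-3-(propan-2-yloxy)benzaldehyde
Conditions: 2-bromopropane, K2CO3, DMF, 60 °C
Reagents that add atoms: 2-bromopropane, CC(C)Br
Why: Williamson etherification marks the future bay oxygen of ring C with the same isopropyl group as in 9.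

Step 9
Reactants: 13 4-(benzyloxy)-2-bromo-5-methoxy-3-(propan-2-yloxy)benzaldehyde
Product: 15 4-(benzyloxy)-2-bromo-5-methoxy-3-(propan-2-yloxy)phenol, via aryl formate 14 (not isolated)
Conditions: mCPBA, CH2Cl2, 0 °C to rt; then K2CO3 (cat.), MeOH, rt
Reagents that add atoms: 3-chloroperoxybenzoic acid, OOC(=O)c1cccc(Cl)c1
Why: Baeyer–Villiger (Dakin-type) oxidation with aryl migration, favoured by the para benzyloxy group, gives the formate, which methanolysis converts into the phenol.

Step 10
Reactants: 15 4-(benzyloxy)-2-bromo-5-methoxy-3-(propan-2-yloxy)phenol; 8 2-(3,5-dimethoxyphenoxy)-1-iodo-3,5-dimethoxybenzene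
Product: 16 2-(benzyloxy)-4-bromo-5-[2-(3,5-dimethoxyphenoxy)-3,5-dimethoxyphenoxy]-1-methoxy-3-(propan-2-yloxy)benzene
Conditions: CuI (10 mol%), picolinic acid (20 mol%), K3PO4, DMSO, 90 °C
Reagents that add atoms: none
Why: Ullmann-type O-arylation in which the aryl iodide should react in preference to the C–Br bond of the electron-rich bromophenolate.

Step 11
Reactants: 16 2-(benzyloxy)-4-bromo-5-[2-(3,5-dimethoxyphenoxy)-3,5-dimethoxyphenoxy]-1-methoxy-3-(propan-2-yloxy)benzene
Product: 17 2-(benzyloxy)-6-(3,5-dimethoxyphenoxy)-3,7,9-trimethoxy-1-(propan-2-yloxy)dibenzo[b,d]furan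
Conditions: Pd(OAc)2 (10 mol%), PCy3·HBF4 (20 mol%), PivOH (30 mol%), K2CO3, DMA, 130 °C
Reagents that add atoms: none
Why: Intramolecular Pd-catalysed direct C–H arylation (concerted metalation–deprotonation) closes the furan ring, and the only C–H that can give a five-membered ring is the one ortho to the ether oxygen on ring D.

Step 12
Reactants: 17 2-(benzyloxy)-6-(3,5-dimethoxyphenoxy)-3,7,9-trimethoxy-1-(propan-2-yloxy)dibenzo[b,d]furan
Product: 18 6-(3,5-dimethoxyphenoxy)-3,7,9-trimethoxy-1-(propan-2-yloxy)dibenzo[b,d]furan-2-ol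
Conditions: H2 (1 atm), 10% Pd/C, EtOAc–MeOH, rt
Reagents that add atoms: none
Why: Hydrogenolysis cleaves only the benzyl ether, since the methyl, isopropyl and diaryl ethers are inert and no halogen is left.

Step 13
Reactants: 18 6-(3,5-dimethoxyphenoxy)-3,7,9-trimethoxy-1-(propan-2-yloxy)dibenzo[b,d]furan-2-ol; 9 2-(3,5-dimethoxyphenoxy)-1-iodo-5-methoxy-3-(propan-2-yloxy)benzene
Product: 19 6-(3,5-dimethoxyphenoxy)-2-[2-(3,5-dimethoxyphenoxy)-5-methoxy-3-(propan-2-yloxy)phenoxy]-3,7,9-trimethoxy-1-(propan-2-yloxy)dibenzo[b,d]furan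
Conditions: CuI (20 mol%), picolinic acid (40 mol%), K3PO4, DMSO, 110 °C
Reagents that add atoms: none
Why: Ullmann-type O-arylation with the picolinic acid ligand system, which is precedented for 2,6-disubstituted phenols and ortho-substituted aryl iodides, forms the first dioxin C–O bond.

Step 14
Reactants: 19 6-(3,5-dimethoxyphenoxy)-2-[2-(3,5-dimethoxyphenoxy)-5-methoxy-3-(propan-2-yloxy)phenoxy]-3,7,9-trimethoxy-1-(propan-2-yloxy)dibenzo[b,d]furan
Product: 20 6-(3,5-dimethoxyphenoxy)-2-[2-(3,5-dimethoxyphenoxy)-3-hydroxy-5-methoxyphenoxy]-3,7,9-trimethoxydibenzo[b,d]furan-1-ol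
Conditions: BCl3 (5 equiv), CH2Cl2, −78 to 0 °C; then MeOH, aq. NaHCO3
Reagents that add atoms: none
Why: Lewis-acid ether cleavage with BCl3 removes the secondary isopropyl groups, which ionize readily, faster than the methyl groups and frees exactly the two phenols needed for ring closure.

Step 15
Reactants: 20 6-(3,5-dimethoxyphenoxy)-2-[2-(3,5-dimethoxyphenoxy)-3-hydroxy-5-methoxyphenoxy]-3,7,9-trimethoxydibenzo[b,d]furan-1-ol
Product: 22 octa-O-methyl phlorofucofuroeckol A in which only the hydroxyl ortho to the 3,5-dimethoxyphenoxy group on the dioxin-fused ring B is free, via cyclohexadienone tautomer 21 (not isolated)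
Conditions: PhI(OAc)2 (1.05 equiv, slow addition), (CF3)2CHOH–CH2Cl2 (4:1), 2 mM, −20 to 0 °C; aq. Na2S2O4 quench
Reagents that add atoms: none
Why: Proposed new method: ligand exchange of the less hindered ring-B phenol on iodine(III) and loss of PhI should give a phenoxonium-type species whose para carbon (the C–H between the OMe-bearing and the aryloxy-bridged carbons) is attacked by the ring-C bay hydroxyl, and the 4-aryloxycyclohexa-2,5-dienone 21 then tautomerizes to the phenol, which makes the C–O bond formation irreversible. The closest known reaction types are hypervalent-iodine oxidative dearomatization of phenols with capture by a tethered oxygen nucleophile (para-quinol ether and spiroether formation) and the oxidative phenol C–O coupling by which eckol-type dioxins are thought to arise in brown algae; capture at a para C–H by a second phenol to close a dibenzodioxin is the untested part. The dioxin closes as a six-membered ring by oxygen attack on the para terminus of the cyclohexadienyl cation (formally 6-endo-trig on the aryloxy-substituted ring C=C, electronically a cation capture), with five of the six ring atoms already in place through the first ether. No stereocentre results, because the sp3 carbon of 21 is lost on tautomerization. The step needs chemoselectivity and regioselectivity: the hindered, hydrogen-bonded bay phenol should exchange on iodine more slowly and its adduct has no nucleophile in reach, attack at the ortho carbon bearing the ring-A ether gives a mixed diaryl ketal that should re-ionize in HFIP, and the other ortho C–H is out of reach of the tether. Slow addition of one equivalent of oxidant at low temperature and the dithionite quench are meant to limit over-oxidation of the product, which is a hydroquinone monoether.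

Step 16
Reactants: 22 octa-O-methyl phlorofucofuroeckol A in which only the hydroxyl ortho to the 3,5-dimethoxyphenoxy group on the dioxin-fused ring B is free
Product: 23 phlorofucofuroeckol A
Conditions: BBr3 (16 equiv), CH2Cl2, −78 °C to rt, Ar; then MeOH, H2O
Reagents that add atoms: none
Why: Lewis-acid demethylation with BBr3 cleaves all eight aryl methyl ethers by bromide attack at methyl, whereas the diaryl ether, dioxin and furan C–O bonds have no sp3 carbon to attack and should survive.

**Compound list**

1 | 4-methoxyphenol | COc1ccc(O)cc1 | starting material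
2 | 2,6-diiodo-4-methoxyphenol | COc1cc(I)c(O)c(I)c1 | intermediate
3 | (3,5-dimethoxyphenyl)boronic acid | COc1cc(OC)cc(B(O)O)c1 | starting material
4 | 2-(3,5-dimethoxyphenoxy)-1,3-diiodo-5-methoxybenzene | COc1cc(I)c(Oc2cc(OC)cc(OC)c2)c(I)c1 | intermediate
5 | [2-(3,5-dimethoxyphenoxy)-3-iodo-5-methoxyphenyl]magnesium chloride (not isolated) | COc1cc(I)c(Oc2cc(OC)cc(OC)c2)c([Mg]Cl)c1 | intermediate
6 | dimethyl [2-(3,5-dimethoxyphenoxy)-3-iodo-5-methoxyphenyl]boronate (not isolated) | COc1cc(I)c(Oc2cc(OC)cc(OC)c2)c(B(OC)OC)c1 | intermediate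
7 | 2-(3,5-dimethoxyphenoxy)-3-iodo-5-methoxyphenol | COc1cc(O)c(Oc2cc(OC)cc(OC)c2)c(I)c1 | intermediate
8 | 2-(3,5-dimethoxyphenoxy)-1-iodo-3,5-dimethoxybenzene | COc1cc(OC)c(Oc2cc(OC)cc(OC)c2)c(I)c1 | intermediate
9 | 2-(3,5-dimethoxyphenoxy)-1-iodo-5-methoxy-3-(propan-2-yloxy)benzene | COc1cc(OC(C)C)c(Oc2cc(OC)cc(OC)c2)c(I)c1 | intermediate
10 | 3,4-dihydroxy-5-methoxybenzaldehyde (5-hydroxyvanillin) | COc1cc(C=O)cc(O)c1O | starting material
11 | 4-(benzyloxy)-3-hydroxy-5-methoxybenzaldehyde | COc1cc(C=O)cc(O)c1OCc1ccccc1 | intermediate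
12 | 4-(benzyloxy)-2-bromo-3-hydroxy-5-methoxybenzaldehyde | COc1cc(C=O)c(Br)c(O)c1OCc1ccccc1 | intermediate
13 | 4-(benzyloxy)-2-bromo-5-methoxy-3-(propan-2-yloxy)benzaldehyde | COc1cc(C=O)c(Br)c(OC(C)C)c1OCc1ccccc1 | intermediate
14 | 4-(benzyloxy)-2-bromo-5-methoxy-3-(propan-2-yloxy)phenyl formate (not isolated) | COc1cc(OC=O)c(Br)c(OC(C)C)c1OCc1ccccc1 | intermediate
15 | 4-(benzyloxy)-2-bromo-5-methoxy-3-(propan-2-yloxy)phenol | COc1cc(O)c(Br)c(OC(C)C)c1OCc1ccccc1 | intermediate
16 | 2-(benzyloxy)-4-bromo-5-[2-(3,5-dimethoxyphenoxy)-3,5-dimethoxyphenoxy]-1-methoxy-3-(propan-2-yloxy)benzene | COc1cc(OC)c(Oc2cc(OC)cc(OC)c2)c(Oc2cc(OC)c(OCc3ccccc3)c(OC(C)C)c2Br)c1 | intermediate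
17 | 2-(benzyloxy)-6-(3,5-dimethoxyphenoxy)-3,7,9-trimethoxy-1-(propan-2-yloxy)dibenzo[b,d]furan | COc1cc(OC)c(Oc2cc(OC)cc(OC)c2)c2oc3cc(OC)c(OCc4ccccc4)c(OC(C)C)c3c12 | intermediate
18 | 6-(3,5-dimethoxyphenoxy)-3,7,9-trimethoxy-1-(propan-2-yloxy)dibenzo[b,d]furan-2-ol | COc1cc(OC)c(Oc2cc(OC)cc(OC)c2)c2oc3cc(OC)c(O)c(OC(C)C)c3c12 | intermediate
19 | 6-(3,5-dimethoxyphenoxy)-2-[2-(3,5-dimethoxyphenoxy)-5-methoxy-3-(propan-2-yloxy)phenoxy]-3,7,9-trimethoxy-1-(propan-2-yloxy)dibenzo[b,d]furan | COc1cc(OC)c(Oc2cc(OC)cc(OC)c2)c2oc3cc(OC)c(Oc4cc(OC)cc(OC(C)C)c4Oc4cc(OC)cc(OC)c4)c(OC(C)C)c3c12 | intermediate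
20 | 6-(3,5-dimethoxyphenoxy)-2-[2-(3,5-dimethoxyphenoxy)-3-hydroxy-5-methoxyphenoxy]-3,7,9-trimethoxydibenzo[b,d]furan-1-ol | COc1cc(OC)c(Oc2cc(OC)cc(OC)c2)c2oc3cc(OC)c(Oc4cc(OC)cc(O)c4Oc4cc(OC)cc(OC)c4)c(O)c3c12 | intermediate
21 | cyclohexadienone tautomer of 22 (dioxin closed, ring B as 2,5-dienone with C=O in place of the phenol and an sp3 C–H at the new C–O carbon; not isolated) | COc1cc(OC)cc(OC2=C3Oc4c(OC)cc5oc6c(Oc7cc(OC)cc(OC)c7)c(OC)cc(OC)c6c5c4OC3C(OC)=CC2=O)c1 | intermediate
22 | octa-O-methyl phlorofucofuroeckol A with the free hydroxyl on ring B ortho to the 3,5-dimethoxyphenoxy group | COc1cc(OC)cc(Oc2c(O)cc(OC)c3c2Oc2c(OC)cc4oc5c(Oc6cc(OC)cc(OC)c6)c(OC)cc(OC)c5c4c2O3)c1 | intermediate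
23 | phlorofucofuroeckol A | Oc1cc(O)cc(Oc2c(O)cc(O)c3c2Oc2c(O)cc4oc5c(Oc6cc(O)cc(O)c6)c(O)cc(O)c5c4c2O3)c1 | target

**Step count and risks**

Total step count: 16. Longest linear sequence: 11 steps (steps 6–16, or steps 1–4 followed by 10–16).

Steps most likely to fail:

1. Step 15 (Proposed new method). What may go wrong: oxidation at the bay phenol instead of the ring-B phenol, persistent ketalization at the ortho carbon that carries the ring-A ether, or over-oxidation of the product to quinoid material. Fallback with known chemistry, setting out from 20: phenolate-selective iodination (I2, NaHCO3, THF–H2O, 0 °C), which leaves the aryl ether rings alone and should place iodine para to each of the two phenolic hydroxyls, gives bis(para-iodo) diol F1. Intramolecular Ullmann etherification of the bay hydroxyl onto the ring-B iodide (CuI, picolinic acid, K3PO4, DMSO, 90 °C, high dilution) then closes the dioxin to iodo-dioxin F2. Hydrogenolysis of the remaining ring-C iodide (H2, Pd/C, Et3N, EtOAc) comes back to the route at 22.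

2. Step 13. What may go wrong: slow coupling of two ortho-flanked partners, so that protodeiodination of 9 and oxidative decomposition of the electron-rich phenolate compete. Fallback, setting out from 9: iodine–magnesium exchange (i-PrMgCl·LiCl, THF, −40 °C), B(OMe)3 and acidic work-up give arylboronic acid F3. Reaction of F3 with (2,4,6-trimethoxyphenyl)iodine(III) diacetate and BF3·OEt2 (CH2Cl2, −78 °C to rt) gives aryl(2,4,6-trimethoxyphenyl)iodonium tetrafluoroborate F4. The potassium phenolate of 18 (t-BuOK, toluene, rt) is then arylated without metal by ligand coupling at iodine(III), with transfer of the less electron-rich, ortho-substituted aryl group, which comes back to the route at 19.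

3. Step 10. What may go wrong: copper insertion into the C–Br bond of the ortho-bromophenolate, leading to self-condensation or debromination instead of cross-coupling. Fallback, setting out from 8: iodine–magnesium exchange (i-PrMgCl·LiCl, THF, −40 °C), B(OMe)3 and acidic work-up give arylboronic acid F5. Chan–Lam coupling of F5 with 15 (Cu(OAc)2, pyridine, 4 Å MS, CH2Cl2, air, rt) leaves the C–Br bond untouched and comes back to the route at 16.

Further compounds
F1 | step 15 | bis(para-iodo) diol: 20 carrying iodine para to each phenolic hydroxyl | COc1cc(OC)c(Oc2cc(OC)cc(OC)c2)c2oc3c(I)c(OC)c(Oc4c(I)c(OC)cc(O)c4Oc4cc(OC)cc(OC)c4)c(O)c3c12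
F2 | step 15 | iodo-dioxin: 22 carrying iodine on the ring-C C–H | COc1cc(OC)cc(Oc2c(O)cc(OC)c3c2Oc2c(OC)c(I)c4oc5c(Oc6cc(OC)cc(OC)c6)c(OC)cc(OC)c5c4c2O3)c1
F3 | step 13 | [2-(3,5-dimethoxyphenoxy)-5-methoxy-3-(propan-2-yloxy)phenyl]boronic acid | COc1cc(OC(C)C)c(Oc2cc(OC)cc(OC)c2)c(B(O)O)c1
F4 | step 13 | [2-(3,5-dimethoxyphenoxy)-5-methoxy-3-(propan-2-yloxy)phenyl](2,4,6-trimethoxyphenyl)iodonium tetrafluoroborate | COc1cc(OC(C)C)c(Oc2cc(OC)cc(OC)c2)c([I+]c2c(OC)cc(OC)cc2OC)c1.F[B-](F)(F)F
F5 | step 10 | [2-(3,5-dimethoxyphenoxy)-3,5-dimethoxyphenyl]boronic acid | COc1cc(OC)c(Oc2cc(OC)cc(OC)c2)c(B(O)O)c1
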